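A small charge of catalyst, 0.00100 M in the cedar run, takes off starting material at a fractional rate of 0.0112 s⁻¹ over the first 8.4 s. The same charge in the alder run reads 0.0593 s⁻¹ between 36 s and 48 s, with 71.4% of its charge turned. That is the fastest rung of a ladder of fractional rates. Below it stands the start of the birch run, 0.0212 s⁻¹ with twice the catalyst of the cedar run, which reads as an order in catalyst of 0.924. Below that, at 0.0118 s⁻¹ and 0.0101 s⁻¹, stand the starts of the alder and ash runs, close to the cedar run, so the order in starting material reads near 1. The start of the elm run, reckoned at 0.00558 s⁻¹ with half the catalyst of the cedar run, is the slowest rung.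

| flask | starting material | catalyst | time |
|---|---|---|---|
| cedar | 0.200 M | 0.00100 M |  |
| ash | 0.120 M | 0.00100 M |  |
| birch | 0.200 M | 0.00200 M |  |
| alder | 0.600 M | 0.00100 M |  |
| elm | 0.400 M | 5.00 × 10⁻⁴ M | 62 s |

| run | time / s | [starting material] / M |
|---|---|---|
| cedar run | 2.8 | 0.1923 |
| cedar run | 8.4 | 0.1821 |
| cedar run | 16 | 0.1656 |
| cedar run | 25 | 0.1495 |
| cedar run | 36 | 0.1255 |
| cedar run | 48 | 0.1005 |
| cedar run | 62 | 0.0802 |
| ash run | 2.8 | 0.1168 |
| ash run | 8.4 | 0.1102 |
| ash run | 16 | 0.1016 |
| ash run | 25 | 0.0889 |
| ash run | 36 | 0.0784 |
| ash run | 48 | 0.0628 |
| ash run | 62 | 0.0541 |
| birch run | 2.8 | 0.1861 |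
| birch run | 8.4 | 0.1674 |
| birch run | 16 | 0.1437 |
| birch run | 25 | 0.1152 |
| birch run | 36 | 0.0901 |
| birch run | 48 | 0.0648 |
| birch run | 62 | 0.0445 |
| alder run | 2.8 | 0.5824 |
| alder run | 8.4 | 0.5434 |
| alder run | 16 | 0.4743 |
| alder run | 25 | 0.3659 |
| alder run | 36 | 0.2303 |
| alder run | 48 | 0.1131 |
| alder run | 62 | 0.0422 |

(each reading ± 0.002 M)

- Overall: starting material -> target, with catalyst as catalyst.
- Constant volume, constant temperature.
- The analysis sees a species whether free or bound.
- An order is taken over about fifteen percent of the charge, up and down.

1. apparent order in [catalyst] of the starting rate, round the charge of the cedar run (the rate where two percent of its starting material have turned into target)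
2. apparent order in [starting material] of the starting rate, round the charge of the cedar run (the rate where two percent of its starting material have turned into target) (one fixed amount of target, the same in the runs compared)
3. the ash run starts with 0.0800 M less of starting material than the cedar run, and with no target. Compared where both hold the same amount of starting material, once fifteen percent of what the ash run was charged with has turned into target, is the ash run faster, slower or alike (within a tenth)?
4. starting material in the elm run at 62 s, as a share of the starting material charged

The present reckoning takes two routes, autocatalysis on top of the catalyst route: the fractional rate is the catalyst term plus a constant times target, and the alder rung reads that constant as 0.112 M⁻¹ s⁻¹. Dividing the target route by the catalyst route removes both starting material and time, and leaves target over a fixed amount. As a fraction of the charge, that amount is 12.4% for the elm run; call it the crossover share, the fraction turned when the two routes run level. It scales with catalyst and inversely with the charge of starting material, so it reads 49.7% for the cedar run and 16.6% for the alder run. Integrating the two routes leaves 29.2% in the elm run at 62 s. At equal starting material, the ash run reckons at 0.595 of the cedar rate, so it is slower.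

The forecast holds that “the target speeds the reaction up”, and gives 0.8 in catalyst, 1 in starting material, slower for the ash run and 34% for the elm run. Its elm value is higher than the present one, and its catalyst order lower.

The flask gives 0.95 in catalyst, 1.0 in starting material, slower for the ash run at a ratio of 0.63, and 31.4% for the elm run.

    catalyst + starting material → target + catalyst (11.00 M⁻¹ s⁻¹)
    catalyst + target ⇌ catalyst-product complex, settled at all times (10.90 M⁻¹)
    starting material + target → 2 target (0.1340 M⁻¹ s⁻¹)

The step in which target turns starting material into more target carries the elm run: without it, 79.3% of the charge stays at 62 s instead of 31.4%, a gap of 48 percentage points. By then the elm run has turned 68.6% of its charge, 5.53 times its crossover share. In the alder run, the crossover share of 16.6% puts a quarter of the charge turned at 15.4 s, and the flask took 18.1 s.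

The earlier runs and the new flask were computed for an exercise; scatter was added.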